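**Retrosynthetic overview** (side-chain carbons are counted C1' at the ring out to C32')
1. No ring is built. The naphthoquinone bicycle is bought as menadione, masked at the start as the hydroquinone dimethyl ether, and unmasked by oxidative demethylation in the last step.
2. C20'-C21' and C8'-C9' are cut as allylic sulfone alkylations. Both C15 blocks come from (2E,6E)-farnesol, and both sulfonyl groups are removed together.
3. The key disconnection is C6'-C7'. An intermolecular Evans syn-aldol between a propionyl oxazolidinone and the aryl-bearing C1'-C6' aldehyde sets C7' as R. The C6' hydroxyl is then removed by radical deoxygenation.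
4. The aldehyde comes from the geranylated arene (aryl Grignard plus geranyl bromide) by cleavage of the terminal isopropylidene group. Every E-olefin is therefore inherited from geraniol or farnesol.

Assumption: geraniol and (2E,6E)-farnesol are used as geometrically pure commercial grades, and the transient epoxide carbon and the sulfonyl-bearing carbons C9' and C21' are left undefined because they are cleaved or end as CH2.

**Step 1**
Reactants: 1 menadione (2-methylnaphthalene-1,4-dione)
Product: 3 1,4-dimethoxy-2-methylnaphthalene, via menadiol 2 (not isolated)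
Conditions: Na2S2O4, Bu4NBr (cat.), THF/H2O, rt; then aq KOH, Me2SO4, rt, N2
Reagents that add atoms: dimethyl sulfate COS(=O)(=O)OC
Why: Reductive methylation, in which dithionite reduces the quinone to the hydroquinone and its dianion undergoes a double Williamson O-methylation in the same flask before air can re-oxidise it, masking the quinone against all later carbanions, hydrides and radicals.

**Step 2**
Reactants: 3 1,4-dimethoxy-2-methylnaphthalene
Product: 4 2-bromo-1,4-dimethoxy-3-methylnaphthalene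
Conditions: Br2 (1.05 equiv), CH2Cl2, 0 °C
Reagents that add atoms: bromine BrBr
Why: Electrophilic aromatic bromination goes to C3, the only open position of the strongly activated dialkoxy ring.

**Step 3**
Reactants: 5 geraniol
Product: 6 geranyl bromide ((2E)-1-bromo-3,7-dimethylocta-2,6-diene)
Conditions: PBr3 (0.4 equiv), Et2O, -10 to 0 °C, used crude
Reagents that add atoms: phosphorus tribromide BrP(Br)Br
Why: SN2 displacement of the phosphite ester of a primary allylic alcohol by bromide at low temperature proceeds without allylic transposition or loss of the E geometry.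

**Step 4**
Reactants: 4 2-bromo-1,4-dimethoxy-3-methylnaphthalene; 6 geranyl bromide
Product: 8 geranyl arene (2-[(2E)-3,7-dimethylocta-2,6-dien-1-yl]-1,4-dimethoxy-3-methylnaphthalene), via aryl Grignard 7 (not isolated)
Conditions: Mg, THF, reflux; then CuI (10 mol %), 6, THF, 0 °C to rt
Reagents that add atoms: none
Why: Grignard formation followed by copper-catalysed SN2 allylic substitution at the unhindered primary carbon of 6 forms the aryl-C1' bond with retention of the E-olefin, because the fully substituted gamma carbon is too hindered for SN2' attack.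

**Step 5**
Reactants: 8 geranyl arene
Product: 9 terminal epoxide (2-[(2E)-5-(3,3-dimethyloxiran-2-yl)-3-methylpent-2-en-1-yl]-1,4-dimethoxy-3-methylnaphthalene, racemic at the oxirane CH)
Conditions: mCPBA (1.0 equiv), CH2Cl2, -20 to 0 °C
Reagents that add atoms: mCPBA OOC(=O)c1cccc(Cl)c1
Why: Prilezhaev epoxidation with one equivalent of peracid picks the exposed isopropylidene olefin because C2'=C3' is shielded by the ortho,ortho'-disubstituted naphthyl group, and the new racemic epoxide stereocentre disappears in step 6.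

**Step 6**
Reactants: 9 terminal epoxide
Product: 10 aldehyde ((4E)-6-(1,4-dimethoxy-3-methylnaphthalen-2-yl)-4-methylhex-4-enal)
Conditions: H5IO6 (1.2 equiv), THF/Et2O, 0 °C
Reagents that add atoms: none
Why: Periodic acid opens the epoxide to the glycol and cleaves it in the same pot (Malaprade cleavage), which expels acetone and leaves the E-trisubstituted olefin and the aryl ethers untouched.

**Step 7**
Reactants: 10 aldehyde; 11 (4R)-4-benzyl-3-propanoyl-1,3-oxazolidin-2-one
Product: 14 aldol adduct ((4R)-4-benzyl-3-[(2R,3S,6E)-8-(1,4-dimethoxy-3-methylnaphthalen-2-yl)-3-hydroxy-2,6-dimethyloct-6-enoyl]-1,3-oxazolidin-2-one), via boron enolate 12 (not isolated), via boron aldolate 13 (not isolated)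
Conditions: 11, Bu2BOTf (1.15 equiv), Et3N (1.3 equiv), CH2Cl2, 0 °C; 10, -78 to 0 °C; then pH 7 buffer, MeOH, 30% H2O2, 0 °C
Reagents that add atoms: none
Why: Evans syn-aldol reaction, in which soft enolisation gives only the Z-boron enolate and this adds to 10 through a Zimmerman-Traxler chair on the face away from the benzyl group, so the C6'-C7' bond forms with C7' fixed as R (2R in the acyl chain) and the sacrificial carbinol C6' as S in more than 95:5 dr.

**Step 8**
Reactants: 14 aldol adduct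
Product: 15 thiocarbonylimidazolide (O-(imidazol-1-ylcarbonothioyl) derivative of 14 at the 3S carbinol)
Conditions: 1,1'-thiocarbonyldiimidazole (2 equiv), DMAP (cat.), CH2Cl2, rt to 40 °C
Reagents that add atoms: 1,1'-thiocarbonyldiimidazole S=C(n1ccnc1)n1ccnc1
Why: Thioacylation of the secondary alcohol with a neutral acyl-transfer reagent (first half of the Barton-McCombie deoxygenation) avoids the strong base of xanthate formation, which would trigger retro-aldol cleavage or epimerisation at C7'.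

**Step 9**
Reactants: 15 thiocarbonylimidazolide
Product: 16 deoxygenated imide ((4R)-4-benzyl-3-[(2R,6E)-8-(1,4-dimethoxy-3-methylnaphthalen-2-yl)-2,6-dimethyloct-6-enoyl]-1,3-oxazolidin-2-one)
Conditions: Bu3SnH (2 equiv), AIBN (cat.), toluene, 100 °C
Reagents that add atoms: none
Why: Barton-McCombie radical deoxygenation, in which the stannyl radical adds to C=S, the C6'-O bond fragments, and the secondary radical (only slow 4-exo or 5-endo cyclisation modes open to it) abstracts hydrogen from Bu3SnH while the neighbouring C7' centre is not touched.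

**Step 10**
Reactants: 16 deoxygenated imide
Product: 17 alcohol ((2R,6E)-8-(1,4-dimethoxy-3-methylnaphthalen-2-yl)-2,6-dimethyloct-6-en-1-ol)
Conditions: LiBH4, THF/Et2O, 0 °C to rt; aq NH4Cl
Reagents that add atoms: none
Why: Reductive cleavage of the auxiliary, in which borohydride attacks the more electrophilic exocyclic imide carbonyl and reduces it to the primary alcohol under conditions too weakly basic to epimerise C7', and the oxazolidinone is recovered.

**Step 11**
Reactants: 17 alcohol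
Product: 18 iodide (2-[(2E,7R)-8-iodo-3,7-dimethyloct-2-en-1-yl]-1,4-dimethoxy-3-methylnaphthalene)
Conditions: I2, PPh3, imidazole, CH2Cl2, 0 °C to rt
Reagents that add atoms: iodine II
Why: Appel-type iodination (Garegg-Samuelsson conditions) converts the primary alcohol by SN2 at C8', one carbon away from the stereocentre, which therefore stays R.

**Step 12**
Reactants: 19 (2E,6E)-farnesol
Product: 20 (2E,6E)-farnesyl bromide
Conditions: PBr3 (0.4 equiv), Et2O, -10 to 0 °C, used crude
Reagents that add atoms: phosphorus tribromide BrP(Br)Br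
Why: SN2 bromination of the primary allylic alcohol through its phosphite ester keeps both E-olefins in place.

**Step 13**
Reactants: 20 (2E,6E)-farnesyl bromide
Product: 21 farnesyl phenyl sulfone ({[(2E,6E)-3,7,11-trimethyldodeca-2,6,10-trien-1-yl]sulfonyl}benzene)
Conditions: PhSO2Na, DMF, rt
Reagents that add atoms: sodium benzenesulfinate [Na+].[O-]S(=O)c1ccccc1
Why: SN2 S-alkylation of the soft sulfinate anion by the primary allylic bromide in a dipolar aprotic solvent gives the sulfone without allylic shift.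

**Step 14**
Reactants: 21 farnesyl phenyl sulfone
Product: 22 hydroxy sulfone ((2E,6E,10E)-2,6,10-trimethyl-12-(phenylsulfonyl)dodeca-2,6,10-trien-1-ol)
Conditions: SeO2 (0.2 equiv), t-BuOOH (3 equiv), salicylic acid (0.1 equiv), CH2Cl2, 0 °C to rt, stopped near 60% conversion, 21 recovered for step 19
Reagents that add atoms: tert-butyl hydroperoxide CC(C)(C)OO; selenium dioxide (catalytic oxygen carrier) O=[Se]=O
Why: Catalytic SeO2 allylic oxidation (Riley oxidation in the Sharpless-Umbreit version, ene reaction then [2,3]-sigmatropic shift) attacks the most electron-rich terminal olefin at its E-methyl group, so the new allylic alcohol is E and the sulfone-deactivated proximal olefin is spared.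

**Step 15**
Reactants: 22 hydroxy sulfone
Product: 23 silyl ether (tert-butyldimethylsilyl ether of 22)
Conditions: TBSCl, imidazole, CH2Cl2, rt
Reagents that add atoms: tert-butyldimethylsilyl chloride CC(C)(C)[Si](C)(C)Cl
Why: Imidazole-promoted silylation removes the hydroxyl proton so that one equivalent of base gives a clean carbanion in step 16.

**Step 16**
Reactants: 23 silyl ether; 18 iodide
Product: 25 coupled sulfone (2-[(2E,7R,10E,14E,18E)-20-(tert-butyldimethylsilyloxy)-3,7,11,15,19-pentamethyl-9-(phenylsulfonyl)icosa-2,10,14,18-tetraen-1-yl]-1,4-dimethoxy-3-methylnaphthalene, C9' epimers), via lithiated sulfone 24 (not isolated)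
Conditions: 23 (1.2 equiv), n-BuLi, THF/DMPU, -78 °C; then 18, -78 °C to rt
Reagents that add atoms: none
Why: Alkylation of an alpha-lithiated allylic sulfone (Biellmann-Julia type coupling) occurs at the alpha carbon by SN2 on the primary iodide, forms C8'-C9' without touching C7', and gives C9' epimers that do not matter because this carbon ends as CH2.

**Step 17**
Reactants: 25 coupled sulfone
Product: 26 allylic alcohol (2-[(2E,7R,10E,14E,18E)-20-hydroxy-3,7,11,15,19-pentamethyl-9-(phenylsulfonyl)icosa-2,10,14,18-tetraen-1-yl]-1,4-dimethoxy-3-methylnaphthalene)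
Conditions: Bu4NF, THF, 0 °C to rt
Reagents that add atoms: none
Why: Fluoride-driven desilylation relies on the strong Si-F bond and leaves sulfone, olefins and aryl ethers alone.

**Step 18**
Reactants: 26 allylic alcohol
Product: 27 allylic bromide (2-[(2E,7R,10E,14E,18E)-20-bromo-3,7,11,15,19-pentamethyl-9-(phenylsulfonyl)icosa-2,10,14,18-tetraen-1-yl]-1,4-dimethoxy-3-methylnaphthalene)
Conditions: CBr4, PPh3, CH2Cl2, -20 to 0 °C, used at once
Reagents that add atoms: carbon tetrabromide BrC(Br)(Br)Br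
Why: Appel bromination replaces the primary allylic hydroxyl by SN2 under neutral conditions, so the E-olefin neither shifts nor isomerises.

**Step 19**
Reactants: 21 farnesyl phenyl sulfone; 27 allylic bromide
Product: 29 bis-sulfone (2-[(2E,7R,10E,14E,18E,22E,26E)-3,7,11,15,19,23,27,31-octamethyl-9,21-bis(phenylsulfonyl)dotriaconta-2,10,14,18,22,26,30-heptaen-1-yl]-1,4-dimethoxy-3-methylnaphthalene, epimers at C9' and C21'), via lithiated farnesyl sulfone 28 (not isolated)
Conditions: 21 (1.3 equiv), n-BuLi, THF, -78 °C; then 27, -78 to -20 °C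
Reagents that add atoms: none
Why: Second allylic sulfone alkylation, in which carbanion 28 displaces the very reactive allylic bromide at -78 °C faster than it can remove the more hindered and less acidic C9'-H, forming C20'-C21' with all olefins in place.

**Step 20**
Reactants: 29 bis-sulfone
Product: 30 hydroquinone dimethyl ether (2-[(2E,7R,10E,14E,18E,22E,26E)-3,7,11,15,19,23,27,31-octamethyldotriaconta-2,10,14,18,22,26,30-heptaen-1-yl]-1,4-dimethoxy-3-methylnaphthalene)
Conditions: LiEt3BH (6 equiv), PdCl2(dppp) (10 mol %), THF, 0 °C to rt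
Reagents that add atoms: none
Why: Palladium-catalysed hydride desulfonylation (Tsuji-Trost type ionisation, Inomata-Kotake conditions), in which zerovalent palladium formed in situ ionises each allylic sulfone to a pi-allyl complex and hydride goes to the less substituted terminus, removing both sulfonyl groups with the trisubstituted E-olefins kept in place.

**Step 21**
Reactants: 30 hydroquinone dimethyl ether
Product: 31 target (2-methyl-3-[(2E,7R,10E,14E,18E,22E,26E)-3,7,11,15,19,23,27,31-octamethyldotriaconta-2,10,14,18,22,26,30-heptaen-1-yl]naphthalene-1,4-dione)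
Conditions: (NH4)2Ce(NO3)6 (2.5 equiv), MeCN/CH2Cl2/H2O, 0 °C
Reagents that add atoms: water O
Why: Oxidative demethylation, in which two one-electron oxidations by tetravalent cerium and attack of water at the two ipso carbons release methanol and the 1,4-quinone much faster than the isolated olefins or the remote C7' centre can react.

**Compound list**
1 | menadione (2-methylnaphthalene-1,4-dione) | CC1=CC(=O)c2ccccc2C1=O | starting material
2 | menadiol (2-methylnaphthalene-1,4-diol), not isolated | Cc1cc(O)c2ccccc2c1O | intermediate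
3 | 1,4-dimethoxy-2-methylnaphthalene | Cc1cc(OC)c2ccccc2c1OC | intermediate
4 | 2-bromo-1,4-dimethoxy-3-methylnaphthalene | Cc1c(Br)c(OC)c2ccccc2c1OC | intermediate
5 | geraniol ((2E)-3,7-dimethylocta-2,6-dien-1-ol) | CC(C)=CCC/C(C)=C/CO | starting material
6 | geranyl bromide ((2E)-1-bromo-3,7-dimethylocta-2,6-diene) | CC(C)=CCC/C(C)=C/CBr | intermediate
7 | aryl Grignard ((1,4-dimethoxy-3-methylnaphthalen-2-yl)magnesium bromide), not isolated | Cc1c([Mg]Br)c(OC)c2ccccc2c1OC | intermediate
8 | geranyl arene (2-[(2E)-3,7-dimethylocta-2,6-dien-1-yl]-1,4-dimethoxy-3-methylnaphthalene) | CC(C)=CCC/C(C)=C/Cc1c(C)c(OC)c2ccccc2c1OC | intermediate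
9 | terminal epoxide (2-[(2E)-5-(3,3-dimethyloxiran-2-yl)-3-methylpent-2-en-1-yl]-1,4-dimethoxy-3-methylnaphthalene, racemic) | CC1(C)OC1CC/C(C)=C/Cc1c(C)c(OC)c2ccccc2c1OC | intermediate
10 | aldehyde ((4E)-6-(1,4-dimethoxy-3-methylnaphthalen-2-yl)-4-methylhex-4-enal) | O=CCC/C(C)=C/Cc1c(C)c(OC)c2ccccc2c1OC | intermediate
11 | (4R)-4-benzyl-3-propanoyl-1,3-oxazolidin-2-one | CCC(=O)N1[C@H](Cc2ccccc2)COC1=O | starting material
12 | boron enolate ((4R)-4-benzyl-3-[(1Z)-1-(dibutylboranyloxy)prop-1-en-1-yl]-1,3-oxazolidin-2-one), not isolated | C/C=C(\OB(CCCC)CCCC)N1[C@H](Cc2ccccc2)COC1=O | intermediate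
13 | boron aldolate (O-dibutylboranyl derivative of 14), not isolated | C[C@@H](C(=O)N1[C@H](Cc2ccccc2)COC1=O)[C@@H](OB(CCCC)CCCC)CC/C(C)=C/Cc1c(C)c(OC)c2ccccc2c1OC | intermediate
14 | aldol adduct ((4R)-4-benzyl-3-[(2R,3S,6E)-8-(1,4-dimethoxy-3-methylnaphthalen-2-yl)-3-hydroxy-2,6-dimethyloct-6-enoyl]-1,3-oxazolidin-2-one) | C[C@@H](C(=O)N1[C@H](Cc2ccccc2)COC1=O)[C@@H](O)CC/C(C)=C/Cc1c(C)c(OC)c2ccccc2c1OC | intermediate
15 | thiocarbonylimidazolide (O-(imidazol-1-ylcarbonothioyl) derivative of 14, 2R,3S) | C[C@@H](C(=O)N1[C@H](Cc2ccccc2)COC1=O)[C@@H](OC(=S)n1ccnc1)CC/C(C)=C/Cc1c(C)c(OC)c2ccccc2c1OC | intermediate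
16 | deoxygenated imide ((4R)-4-benzyl-3-[(2R,6E)-8-(1,4-dimethoxy-3-methylnaphthalen-2-yl)-2,6-dimethyloct-6-enoyl]-1,3-oxazolidin-2-one) | C[C@@H](C(=O)N1[C@H](Cc2ccccc2)COC1=O)CCC/C(C)=C/Cc1c(C)c(OC)c2ccccc2c1OC | intermediate
17 | alcohol ((2R,6E)-8-(1,4-dimethoxy-3-methylnaphthalen-2-yl)-2,6-dimethyloct-6-en-1-ol) | C[C@@H](CO)CCC/C(C)=C/Cc1c(C)c(OC)c2ccccc2c1OC | intermediate
18 | iodide (2-[(2E,7R)-8-iodo-3,7-dimethyloct-2-en-1-yl]-1,4-dimethoxy-3-methylnaphthalene) | C[C@@H](CI)CCC/C(C)=C/Cc1c(C)c(OC)c2ccccc2c1OC | intermediate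
19 | (2E,6E)-farnesol | CC(C)=CCC/C(C)=C/CC/C(C)=C/CO | starting material
20 | (2E,6E)-farnesyl bromide | CC(C)=CCC/C(C)=C/CC/C(C)=C/CBr | intermediate
21 | farnesyl phenyl sulfone ({[(2E,6E)-3,7,11-trimethyldodeca-2,6,10-trien-1-yl]sulfonyl}benzene) | CC(C)=CCC/C(C)=C/CC/C(C)=C/CS(=O)(=O)c1ccccc1 | intermediate
22 | hydroxy sulfone ((2E,6E,10E)-2,6,10-trimethyl-12-(phenylsulfonyl)dodeca-2,6,10-trien-1-ol) | OC/C(C)=C/CC/C(C)=C/CC/C(C)=C/CS(=O)(=O)c1ccccc1 | intermediate
23 | silyl ether (tert-butyldimethylsilyl ether of 22) | CC(C)(C)[Si](C)(C)OC/C(C)=C/CC/C(C)=C/CC/C(C)=C/CS(=O)(=O)c1ccccc1 | intermediate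
24 | lithiated sulfone (23 lithiated at the sulfonyl-bearing carbon), not isolated | CC(C)(C)[Si](C)(C)OC/C(C)=C/CC/C(C)=C/CC/C(C)=C/C([Li])S(=O)(=O)c1ccccc1 | intermediate
25 | coupled sulfone (2-[(2E,7R,10E,14E,18E)-20-(tert-butyldimethylsilyloxy)-3,7,11,15,19-pentamethyl-9-(phenylsulfonyl)icosa-2,10,14,18-tetraen-1-yl]-1,4-dimethoxy-3-methylnaphthalene) | CC(C)(C)[Si](C)(C)OC/C(C)=C/CC/C(C)=C/CC/C(C)=C/C(C[C@H](C)CCC/C(C)=C/Cc1c(C)c(OC)c2ccccc2c1OC)S(=O)(=O)c1ccccc1 | intermediate
26 | allylic alcohol (20-hydroxy analogue of 25) | OC/C(C)=C/CC/C(C)=C/CC/C(C)=C/C(C[C@H](C)CCC/C(C)=C/Cc1c(C)c(OC)c2ccccc2c1OC)S(=O)(=O)c1ccccc1 | intermediate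
27 | allylic bromide (20-bromo analogue of 25) | BrC/C(C)=C/CC/C(C)=C/CC/C(C)=C/C(C[C@H](C)CCC/C(C)=C/Cc1c(C)c(OC)c2ccccc2c1OC)S(=O)(=O)c1ccccc1 | intermediate
28 | lithiated farnesyl sulfone (21 lithiated at the sulfonyl-bearing carbon), not isolated | CC(C)=CCC/C(C)=C/CC/C(C)=C/C([Li])S(=O)(=O)c1ccccc1 | intermediate
29 | bis-sulfone (2-[(2E,7R,10E,14E,18E,22E,26E)-3,7,11,15,19,23,27,31-octamethyl-9,21-bis(phenylsulfonyl)dotriaconta-2,10,14,18,22,26,30-heptaen-1-yl]-1,4-dimethoxy-3-methylnaphthalene) | CC(C)=CCC/C(C)=C/CC/C(C)=C/C(S(=O)(=O)c1ccccc1)C/C(C)=C/CC/C(C)=C/CC/C(C)=C/C(C[C@H](C)CCC/C(C)=C/Cc1c(C)c(OC)c2ccccc2c1OC)S(=O)(=O)c1ccccc1 | intermediate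
30 | hydroquinone dimethyl ether (2-[(2E,7R,10E,14E,18E,22E,26E)-3,7,11,15,19,23,27,31-octamethyldotriaconta-2,10,14,18,22,26,30-heptaen-1-yl]-1,4-dimethoxy-3-methylnaphthalene) | CC(C)=CCC/C(C)=C/CC/C(C)=C/CC/C(C)=C/CC/C(C)=C/CC/C(C)=C/CC[C@H](C)CCC/C(C)=C/Cc1c(C)c(OC)c2ccccc2c1OC | intermediate
31 | target (2-methyl-3-[(2E,7R,10E,14E,18E,22E,26E)-3,7,11,15,19,23,27,31-octamethyldotriaconta-2,10,14,18,22,26,30-heptaen-1-yl]naphthalene-1,4-dione) | CC(C)=CCC/C(C)=C/CC/C(C)=C/CC/C(C)=C/CC/C(C)=C/CC/C(C)=C/CC[C@H](C)CCC/C(C)=C/CC1=C(C)C(=O)c2ccccc2C1=O | target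

**Total step count:** 21.
**Longest linear sequence:** 16 steps from menadione (steps 1, 2, 4 to 11 and 16 to 21).

**Three steps most likely to fail**

**Step 5.** The peracid may also attack C2'=C3' or the electron-rich arene.
- The fallback sets out from bromide 4 and comes back at aldehyde 10. It replaces site-selective oxidation by a Johnson-Claisen construction of the E-olefin.
- Grignard 7, made from 4, is allylated with allyl bromide (CuI cat., THF) to 2-allyl-1,4-dimethoxy-3-methylnaphthalene F1.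
- Lemieux-Johnson cleavage (K2OsO2(OH)4 cat., NaIO4, 2,6-lutidine, dioxane/H2O) gives (1,4-dimethoxy-3-methylnaphthalen-2-yl)acetaldehyde F2.
- CH2=C(CH3)MgBr in THF at -78 °C gives racemic 1-(1,4-dimethoxy-3-methylnaphthalen-2-yl)-3-methylbut-3-en-2-ol F3.
- Heating with CH3C(OEt)3 and catalytic propionic acid at 140 °C gives ethyl (4E)-6-(1,4-dimethoxy-3-methylnaphthalen-2-yl)-4-methylhex-4-enoate F4 through a chair [3,3] shift, with E over Z above 95:5.
- i-Bu2AlH in toluene at -78 °C stops at aldehyde 10.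

**Step 8.** The beta-hydroxy imide may eliminate or undergo retro-aldol cleavage during thioacylation.
- The fallback sets out from aldol adduct 14 and comes back at alcohol 17. It keeps the aldol bond but removes the carbonyl before the deoxygenation.
- LiBH4 (THF/Et2O, 0 °C) cleaves the auxiliary to (2S,3S,6E)-8-(1,4-dimethoxy-3-methylnaphthalen-2-yl)-2,6-dimethyloct-6-ene-1,3-diol F5.
- TBSCl and imidazole at 0 °C silylate only the primary hydroxyl, giving (2S,3S,6E)-1-(tert-butyldimethylsilyloxy)-8-(1,4-dimethoxy-3-methylnaphthalen-2-yl)-2,6-dimethyloct-6-en-3-ol F6.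
- With no acidic alpha-proton or carbonyl left, NaH, CS2 and MeI give the O-alkyl S-methyl xanthate of that alcohol F7.
- Bu3SnH and AIBN in toluene give tert-butyl{[(2R,6E)-8-(1,4-dimethoxy-3-methylnaphthalen-2-yl)-2,6-dimethyloct-6-en-1-yl]oxy}dimethylsilane F8.
- Bu4NF releases alcohol 17.

**Step 14.** The yield is low because the internal olefin competes and over-oxidation occurs.
- The fallback sets out from sulfone 21 and comes back at hydroxy sulfone 22. It swaps allylic C-H oxidation for olefin cleavage and rebuilding.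
- NBS in aqueous THF at 0 °C (terminal-selective bromohydrin formation) gives (6E,10E)-3-bromo-2,6,10-trimethyl-12-(phenylsulfonyl)dodeca-6,10-dien-2-ol F9.
- K2CO3 in MeOH closes it to 2,2-dimethyl-3-[(3E,7E)-3,7-dimethyl-9-(phenylsulfonyl)nona-3,7-dien-1-yl]oxirane F10.
- H5IO6 cleaves this to (4E,8E)-4,8-dimethyl-10-(phenylsulfonyl)deca-4,8-dienal F11.
- The stabilised ylide Ph3P=C(CH3)CO2Et in CH2Cl2 gives ethyl (2E,6E,10E)-2,6,10-trimethyl-12-(phenylsulfonyl)dodeca-2,6,10-trienoate F12 by an E-selective Wittig reaction.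
- i-Bu2AlH (2.2 equiv, CH2Cl2, -78 °C) gives 22.

**Further compounds**
F1 | step 5 | 2-allyl-1,4-dimethoxy-3-methylnaphthalene | C=CCc1c(C)c(OC)c2ccccc2c1OC
F2 | step 5 | (1,4-dimethoxy-3-methylnaphthalen-2-yl)acetaldehyde | O=CCc1c(C)c(OC)c2ccccc2c1OC
F3 | step 5 | 1-(1,4-dimethoxy-3-methylnaphthalen-2-yl)-3-methylbut-3-en-2-ol (racemic) | CC(=C)C(O)Cc1c(C)c(OC)c2ccccc2c1OC
F4 | step 5 | ethyl (4E)-6-(1,4-dimethoxy-3-methylnaphthalen-2-yl)-4-methylhex-4-enoate | CCOC(=O)CC/C(C)=C/Cc1c(C)c(OC)c2ccccc2c1OC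
F5 | step 8 | (2S,3S,6E)-8-(1,4-dimethoxy-3-methylnaphthalen-2-yl)-2,6-dimethyloct-6-ene-1,3-diol | C[C@@H](CO)[C@@H](O)CC/C(C)=C/Cc1c(C)c(OC)c2ccccc2c1OC
F6 | step 8 | (2S,3S,6E)-1-(tert-butyldimethylsilyloxy)-8-(1,4-dimethoxy-3-methylnaphthalen-2-yl)-2,6-dimethyloct-6-en-3-ol | C[C@@H](CO[Si](C)(C)C(C)(C)C)[C@@H](O)CC/C(C)=C/Cc1c(C)c(OC)c2ccccc2c1OC
F7 | step 8 | O-[(2S,3S,6E)-1-(tert-butyldimethylsilyloxy)-8-(1,4-dimethoxy-3-methylnaphthalen-2-yl)-2,6-dimethyloct-6-en-3-yl] S-methyl carbonodithioate | C[C@@H](CO[Si](C)(C)C(C)(C)C)[C@@H](OC(=S)SC)CC/C(C)=C/Cc1c(C)c(OC)c2ccccc2c1OC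
F8 | step 8 | tert-butyl{[(2R,6E)-8-(1,4-dimethoxy-3-methylnaphthalen-2-yl)-2,6-dimethyloct-6-en-1-yl]oxy}dimethylsilane | C[C@@H](CO[Si](C)(C)C(C)(C)C)CCC/C(C)=C/Cc1c(C)c(OC)c2ccccc2c1OC
F9 | step 14 | (6E,10E)-3-bromo-2,6,10-trimethyl-12-(phenylsulfonyl)dodeca-6,10-dien-2-ol (racemic) | CC(C)(O)C(Br)CC/C(C)=C/CC/C(C)=C/CS(=O)(=O)c1ccccc1
F10 | step 14 | 2,2-dimethyl-3-[(3E,7E)-3,7-dimethyl-9-(phenylsulfonyl)nona-3,7-dien-1-yl]oxirane (racemic) | CC1(C)OC1CC/C(C)=C/CC/C(C)=C/CS(=O)(=O)c1ccccc1
F11 | step 14 | (4E,8E)-4,8-dimethyl-10-(phenylsulfonyl)deca-4,8-dienal | O=CCC/C(C)=C/CC/C(C)=C/CS(=O)(=O)c1ccccc1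
F12 | step 14 | ethyl (2E,6E,10E)-2,6,10-trimethyl-12-(phenylsulfonyl)dodeca-2,6,10-trienoate | CCOC(=O)/C(C)=C/CC/C(C)=C/CC/C(C)=C/CS(=O)(=O)c1ccccc1
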